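The data come from a simulation for substances that don't exist, noise included.

| flask | substrate | coupling partner | second reagent | protic impurity | remark | time |
|---|---|---|---|---|---|---|
| Wednesday's | 0.080 M | 0.20 M | 0.064 M | 0.016 M | run made earlier |  |
| Saturday's | 0.11 M | 0.20 M | 0.064 M | 0.016 M | run made earlier |  |
| Sunday's | 0.18 M | 0.20 M | 0.064 M | 0.016 M | run made earlier |  |
| green | 0.080 M | 0.200 M | 0.0640 M | 0.0160 M | one stirred flow tank at steady state, fed with the mixture as stated, mean residence time 8.0 min |  |
| teal | 0.080 M | 0.200 M | 0.0640 M | 0.0160 M | a closed flask charged with all of it at once and left for 8.0 min | 8.0 min |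
| amber | 0.080 M | 0.200 M | 0.0640 M (fed, over 4.00 min) | 0.0160 M | a stirred flask in which second reagent is dosed at a steady rate over 4.00 min without added volume, worked up at 8.0 min | 8.0 min |
| ochre | 0.080 M (fed, over 4.00 min) | 0.200 M | 0.0640 M | 0.0160 M | a stirred flask in which substrate is dosed at a steady rate over 4.00 min without added volume, worked up at 8.0 min | 8.0 min |

- Wednesday's (time / min: intermediate / %, target / %): 0.500: 5.6, 0.9; 1.50: 14.5, 1.0; 3.00: 22.7, 3.1; 4.00: 25.6, 4.4; 6.00: 31.7, 8.2; 8.00: 34.4, 9.3
- Saturday's (time / min: intermediate / %, target / %): 1.50: 15.9, 1.5; 3.00: 21.6, 1.8; 5.00: 27.8, 6.1; 6.00: 31.2, 6.2; 8.00: 36.9, 6.7; 10.0: 38.4, 8.6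
- Sunday's (time / min: intermediate / %, target / %): 0.833: 8.5, 0.3; 1.33: 12.3, 0.7; 2.00: 15.2, 1.1; 4.00: 26.3, 2.4; 6.00: 32.6, 2.7; 10.0: 43.0, 4.0

(each reading ± 1 percentage point)

- the stated concentrations are those of everything mixed, before any reaction; amounts are the same in each set-up
- the feed brings no volume worth counting
- the earlier runs were made in a closed, stirred flask

- the set-up with the highest amount of intermediate at the outlet or at the end, in percent of the substrate put in ("none" if the first two lie within 2 percentage points) (green / teal / amber / ochre / none)
- amount of intermediate at the outlet or at the end, in percent of the substrate put in, green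
- amount of intermediate at the outlet or at the end, in percent of the substrate put in, teal
- amount of intermediate at the outlet or at the end, in percent of the substrate put in, amber
- amount of intermediate at the outlet or at the end, in percent of the substrate put in, ochre

Late in Wednesday's run, between 4.00 min and 8.00 min, intermediate plus target gains a fraction 0.0342 min⁻¹ of the charge. But over the first 1.50 min of Wednesday's and Saturday's runs it gained 0.110 min⁻¹, a faster gain than the late one.

At 6.00 min intermediate reads 31.7%, 31.2% and 32.6% on Wednesday, Saturday and Sunday, although substrate differs, so formation looks pseudo-first-order in substrate. We therefore carry the decade time 21.0 min: the time in which substrate falls tenfold by this route at fixed [coupling partner].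

Read with that early constant, Wednesday's late gain means about 31.2% of substrate stood near 6.00 min. With 39.9% seen as products, about 28.9% went somewhere unseen.

Teal repeats Wednesday's charge, so we take 34.4% for it. In ochre the dosed substrate stays 6.00 min on average, which is 0.286 decades, fewer than teal's 0.381, so we put ochre below teal. Amber keeps teal's count. At 10.0 min target reads 0.00720 M on Sunday, lower than Saturday's 0.00946 M despite more substrate, so we read the unseen drain as substrate taking second reagent and place amber above teal.

The forecast differs. It gave 26%, 34.5%, 31% and 24% for green, teal, amber and ochre, with teal best, on “an active reagent dying on its own clock”.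

The flask gives 25.2%, 34.7%, 37.9% and 31.0% in that order, and amber is best.

    second reagent + protic impurity → quenched reagent (k = 0.650 M⁻¹ s⁻¹)
    substrate + second reagent → side product (k = 0.0370 M⁻¹ s⁻¹)
    substrate + coupling partner → intermediate (k = 0.0100 M⁻¹ s⁻¹)
    second reagent + intermediate → target (k = 0.0360 M⁻¹ s⁻¹)

In ochre at 8.00 min, substrate's half-life is 6.8 min by the coupling step and 15 min by the side-product step, a rate ratio of 2.2. Our decade time counted 0.286 decades for ochre, and the flask's substrate has fallen 0.455 decades. Ochre ends with 35.1% of substrate and 26.3% of side product.

For the ochre flask with 0.80 M of coupling partner, the decade time shrinks to 5.24 min, which leaves 7.18% of substrate. That flask computes to 5.30%, with 60.9% intermediate.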